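C1 = lactone C=O, C2 = its CH2, C3 = CH–OO, C4 = C(Me)–O(lactone), C5 = dioxane CH2, C6 = C(Me)(10-phenyldecyl)–OO. Ring A = 1,2-dioxane, ring B = five-membered lactone.
Last disconnection: the C1 carbonyl of ring B goes back to a methyl lactol ether, a change of oxidation level only.
Key disconnection: C5–C6 and O–C3 of ring A, and with them C4–O of ring B, are cut together. This is a formal [3+3] union of the C6–O–O unit of an alpha-methoxy hydroperoxide with the C3–C4–C5 unit of (E)-4-methylpenta-2,4-dienal. Ring A forms first, then ring B, in the same flask.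
Enabling feature: C6 of ring A is a ketone-level carbon bearing the O–O bond, so it is a masked carbonyl oxide (C6 electrophilic, distal O nucleophilic). C3 lies beta to C1, C5 is the terminus of a latent C4=C5 isopropenyl group, and tertiary C4 sits 1,4 to the C1 oxygen of ring B, so all polarities match and the C4 cation is caught inside ring B.
The hydroperoxide comes from ozonolysis in methanol of 2-methyl-12-phenyldodec-1-ene, made by two copper-catalysed Grignard couplings from 1,10-dibromodecane. The dienal comes from methacrolein by Wittig homologation.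

Key step: step 5

Remark: the ketal carbon of 7 and 11 and the anomeric carbon of 14 and 15 arise as mixtures and are erased later, so they carry no descriptor.

Step 1
Reactants: 1 1,10-dibromodecane; 2 phenylmagnesium bromide
Product: 3 (10-bromodecyl)benzene
Conditions: Li2CuCl4 (3 mol%), THF, 0 °C to rt; 1 in threefold excess, recovered by distillation
Reagents that add atoms: none
Why: Copper-catalysed cross-coupling of an aryl Grignard reagent with a primary alkyl bromide (Kochi-type coupling) is reliable, and the excess of the symmetrical dibromide 1 suppresses the second substitution; no stereocentre is formed.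

Step 2
Reactants: 3 (10-bromodecyl)benzene; 4 isopropenylmagnesium bromide
Product: 5 2-methyl-12-phenyldodec-1-ene
Conditions: Li2CuCl4 (3 mol%), NMP (4 equiv), THF, 0 °C to rt
Reagents that add atoms: none
Why: The same copper-catalysed Grignard-alkyl bromide coupling, here with an alkenyl Grignard reagent and NMP as co-solvent, installs the 1,1-disubstituted alkene whose substituted carbon becomes C6; no stereocentre is formed.

Step 3
Reactants: 5 2-methyl-12-phenyldodec-1-ene
Product: 7 2-hydroperoxy-2-methoxy-12-phenyldodecane (racemic), via ketone oxide 6 (not isolated)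
Conditions: O3, CH2Cl2/MeOH, NaHCO3, −78 °C; N2 purge, no reductant, cold concentration
Reagents that add atoms: ozone, [O-][O+]=O; methanol, CO
Why: Ozonolysis in a participating solvent: the primary ozonide of a 1,1-dialkylethylene cleaves toward the more substituted carbonyl oxide 6 and formaldehyde, methanol traps 6 as the alpha-methoxy hydroperoxide, the phenyl ring is inert at this temperature, and the racemic ketal centre is harmless because step 5 planarises it.

Step 4
Reactants: 8 methacrolein; 9 (triphenylphosphoranylidene)acetaldehyde
Product: 10 (2E)-4-methylpenta-2,4-dienal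
Conditions: CH2Cl2, reflux; 8 in excess; distilled and used fresh
Reagents that add atoms: none
Why: Wittig olefination with a formyl-stabilised ylide gives the (E)-enal selectively, and an excess of the volatile aldehyde 8 limits a second homologation.

Step 5
Reactants: 7 2-hydroperoxy-2-methoxy-12-phenyldodecane; 10 (2E)-4-methylpenta-2,4-dienal
Product: 14 (3R,4aS,7aS)-6-methoxy-3,4a-dimethyl-3-(10-phenyldecyl)hexahydrofuro[3,2-c][1,2]dioxine, via peroxy aldehyde 11 (not isolated), via peroxycarbenium ion 12 (not isolated), via oxolanylium ion 13 (not isolated)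
Conditions: (S)-2-{bis[3,5-bis(trifluoromethyl)phenyl](trimethylsilyloxy)methyl}pyrrolidine (20 mol%), PhCO2H (20 mol%), CH2Cl2, 0 °C; then 4 Å MS, TMSOTf (0.6 equiv), −78 to −40 °C; Et3N quench
Reagents that add atoms: none
Why: Proposed new method: in the first stage the (S)-diarylprolinol silyl ether converts 10 into its s-trans (E)-iminium ion, the distal oxygen of hydroperoxide 7 adds to C3, and protonation and hydrolysis of the enamine release 11; in the second stage TMSOTf removes the ketal methoxy group as MeOSiMe3, C5 of the isopropenyl group attacks C6 of peroxycarbenium ion 12, the aldehyde oxygen captures the developing tertiary cation at C4 to give 13, and MeOSiMe3 hands the methoxy group to C1 and regenerates the silyl Lewis acid, so that 7 and 10 are joined without loss of an atom. The closest known reaction types are the aminocatalytic enantioselective beta-peroxidation of enals with tertiary alkyl hydroperoxides and the Lewis-acid cyclisation of unsaturated monoperoxyketals (a peroxy variant of the Prins reaction); their coupling in one flask, the use of a dienal and the termination by a carbonyl oxygen are new. Ring A closes 6-endo-trig at the C4=C5 bond through a chair, and ring B closes 5-exo-trig at the same bond, anti to the incoming C6. C3 is set by the catalyst, whose diaryl(silyloxy)methyl group covers the Re face of C3 so that oxygen enters on the Si face (3S), and C4 follows from C3 because the two-atom C2-C1 tether reaches only the face of C4 that gives the cis-fused bicycle (4S). C6 is set in the chair: 1,2-allylic strain with the C4 methyl group turns the CH2CHO arm on C3 pseudoaxial, and 12 reacts in the geometry that has the long chain anti and the methyl group syn to the O-O bond, which puts the chain equatorial and cis to that arm (6R); both ketal epimers of 11 converge on the same planar ion, but the bias between methyl and n-alkyl is small by nature and is the weakest control element of the route. The step needs 1,4- over 1,6-addition and peroxide retention over epoxide formation in the first stage, which the hard oxygen nucleophile, the poor hemiketal-type leaving group and fast enamine protonation by the acid co-catalyst should secure, and ketal over aldehyde activation in the second stage, which the far more labile tertiary peroxyketal and the low temperature should secure.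

Step 6
Reactants: 14 (3R,4aS,7aS)-6-methoxy-3,4a-dimethyl-3-(10-phenyldecyl)hexahydrofuro[3,2-c][1,2]dioxine
Product: 16 (3R,4aS,7aS)-3,4a-dimethyl-3-(10-phenyldecyl)tetrahydrofuro[3,2-c][1,2]dioxin-6(3H)-one, via lactol 15 (not isolated)
Conditions: CrO3, aq. H2SO4, acetone, 0 °C
Reagents that add atoms: water, O
Why: Jones oxidation: aqueous acid opens the methyl acetal to lactol 15, which chromic acid oxidises at once to the gamma-lactone, both anomers converge, and the dialkyl peroxide, the two quaternary centres and C3 (not enolisable, beta to the new carbonyl) are left untouched under these acidic conditions.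

Compound list
1 | 1,10-dibromodecane | BrCCCCCCCCCCBr | starting material
2 | phenylmagnesium bromide | Br[Mg]c1ccccc1 | starting material
3 | (10-bromodecyl)benzene | BrCCCCCCCCCCc1ccccc1 | intermediate
4 | isopropenylmagnesium bromide | C=C(C)[Mg]Br | starting material
5 | 2-methyl-12-phenyldodec-1-ene | C=C(C)CCCCCCCCCCc1ccccc1 | intermediate
6 | 12-phenyldodecan-2-one O-oxide (ketone oxide) | CC(CCCCCCCCCCc1ccccc1)=[O+][O-] | intermediate
7 | 2-hydroperoxy-2-methoxy-12-phenyldodecane (racemic) | CC(OC)(OO)CCCCCCCCCCc1ccccc1 | intermediate
8 | methacrolein | C=C(C)C=O | starting material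
9 | (triphenylphosphoranylidene)acetaldehyde | O=CC=P(c1ccccc1)(c1ccccc1)c1ccccc1 | starting material
10 | (2E)-4-methylpenta-2,4-dienal | C=C(C)/C=C/C=O | intermediate
11 | (3S)-3-[(2-methoxy-12-phenyldodecan-2-yl)peroxy]-4-methylpent-4-enal (both ketal epimers) | C=C(C)[C@H](CC=O)OOC(C)(OC)CCCCCCCCCCc1ccccc1 | intermediate
12 | peroxycarbenium triflate: 11 after loss of methoxide, C6=O(+)–O–C3, (3S) | C=C(C)[C@H](CC=O)O[O+]=C(C)CCCCCCCCCCc1ccccc1.[O-]S(=O)(=O)C(F)(F)F | intermediate
13 | cis-fused bicyclic oxolanylium triflate, C1=O(+) in ring B, (C3 S, C4 S, C6 R) | C[C@@]1(CCCCCCCCCCc2ccccc2)C[C@]2(C)[O+]=CC[C@@H]2OO1.[O-]S(=O)(=O)C(F)(F)F | intermediate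
14 | (3R,4aS,7aS)-6-methoxy-3,4a-dimethyl-3-(10-phenyldecyl)hexahydrofuro[3,2-c][1,2]dioxine (both anomers) | C[C@@]1(CCCCCCCCCCc2ccccc2)C[C@]2(C)OC(OC)C[C@@H]2OO1 | intermediate
15 | (3R,4aS,7aS)-3,4a-dimethyl-3-(10-phenyldecyl)hexahydrofuro[3,2-c][1,2]dioxin-6-ol (lactol, both anomers) | C[C@@]1(CCCCCCCCCCc2ccccc2)C[C@]2(C)OC(O)C[C@@H]2OO1 | intermediate
16 | (3R,4aS,7aS)-3,4a-dimethyl-3-(10-phenyldecyl)tetrahydrofuro[3,2-c][1,2]dioxin-6(3H)-one (C3 S, C4 S, C6 R in the text locants) | C[C@@]1(CCCCCCCCCCc2ccccc2)C[C@]2(C)OC(=O)C[C@@H]2OO1 | target

Total steps: 6. Longest linear sequence: 5 (steps 1, 2, 3, 5, 6).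

Steps most likely to fail

Step 5.
- **What may go wrong:**
  - In the first stage the hydroperoxide may add 1,6 to the dienyl iminium ion, or the enamine may attack the O–O bond and form an epoxide.
  - In the second stage the C4 cation may lose a proton or undergo a hydride shift before the aldehyde oxygen captures it.
  - Facial discrimination at C6 may be poor. The C6 epimers would then have to be separated at 14 or 16.
- **Fallback** (known chemistry, different ring logic; sets out from 5, returns at 16):
  - A carbonyl-ene reaction of 5 with methyl pyruvate, catalysed by Cu(SbF6)2 and a tert-butyl-bis(oxazoline) ligand (enantiomer chosen for the 2S alcohol), would give methyl (2S)-2-hydroxy-2-methyl-4-methylidene-14-phenyltetradecanoate F1.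
  - DIBAL-H at −78 °C would give (2S)-2-hydroxy-2-methyl-4-methylidene-14-phenyltetradecanal F2.
  - A Still–Gennari olefination would give methyl (2Z,4S)-4-hydroxy-4-methyl-6-methylidene-16-phenylhexadec-2-enoate F3. This lactonises to (5S)-5-methyl-5-(2-methylidene-12-phenyldodecyl)furan-2(5H)-one F4.
  - Mukaiyama–Isayama peroxidation (Co(acac)2, O2, Et3SiH) would give the triethylsilyl peroxide F5 as both C6 epimers.
  - Fluoride would free the hydroperoxide F6.
  - Et3N-promoted 6-exo oxa-Michael closure onto the butenolide would give 16 together with its 6-epimer F7, removed by chromatography.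

Step 6.
- **What may go wrong:** the strongly acidic medium may ionise the tertiary C6–O bond or trigger O–O heterolysis, and chromic acid may attack the benzylic position.
- **Fallback** (sets out from 14, returns at 16): mild hydrolysis (PPTS, wet THF) with isolation of lactol 15. This is followed by a non-acidic, metal-free oxoammonium oxidation (TEMPO, PhI(OAc)2, CH2Cl2, rt). No new compound is made.

Step 3.
- **What may go wrong:** part of the primary ozonide may cleave the other way, and the hydroperoxy ketal may collapse to the ketone during concentration or on silica.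
- **Fallback** (sets out from 5, returns at 7):
  - Ozonolysis in CH2Cl2 with Me2S work-up would give 12-phenyldodecan-2-one F8.
  - HC(OMe)3, MeOH and TsOH would give (11,11-dimethoxydodecyl)benzene F9.
  - Acid-catalysed perhydrolysis with ethereal H2O2 (PPTS, 0 °C) would exchange one methoxy group for OOH to give 7, used crude.

Further compounds
F1 | step 5 | methyl (2S)-2-hydroxy-2-methyl-4-methylidene-14-phenyltetradecanoate | C=C(CCCCCCCCCCc1ccccc1)C[C@](C)(O)C(=O)OC
F2 | step 5 | (2S)-2-hydroxy-2-methyl-4-methylidene-14-phenyltetradecanal | C=C(CCCCCCCCCCc1ccccc1)C[C@](C)(O)C=O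
F3 | step 5 | methyl (2Z,4S)-4-hydroxy-4-methyl-6-methylidene-16-phenylhexadec-2-enoate | C=C(CCCCCCCCCCc1ccccc1)C[C@](C)(O)/C=C\C(=O)OC
F4 | step 5 | (5S)-5-methyl-5-(2-methylidene-12-phenyldodecyl)furan-2(5H)-one | C=C(CCCCCCCCCCc1ccccc1)C[C@@]1(C)C=CC(=O)O1
F5 | step 5 | (5S)-5-methyl-5-{2-methyl-12-phenyl-2-[(triethylsilyl)peroxy]dodecyl}furan-2(5H)-one (both C6 epimers) | CC[Si](CC)(CC)OOC(C)(CCCCCCCCCCc1ccccc1)C[C@@]1(C)C=CC(=O)O1
F6 | step 5 | (5S)-5-(2-hydroperoxy-2-methyl-12-phenyldodecyl)-5-methylfuran-2(5H)-one (both C6 epimers) | CC(CCCCCCCCCCc1ccccc1)(OO)C[C@@]1(C)C=CC(=O)O1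
F7 | step 5 | (3S,4aS,7aS)-3,4a-dimethyl-3-(10-phenyldecyl)tetrahydrofuro[3,2-c][1,2]dioxin-6(3H)-one (6-epimer of 16) | C[C@]1(CCCCCCCCCCc2ccccc2)C[C@]2(C)OC(=O)C[C@@H]2OO1
F0 | step 6 | none | none
F8 | step 3 | 12-phenyldodecan-2-one | CC(=O)CCCCCCCCCCc1ccccc1
F9 | step 3 | (11,11-dimethoxydodecyl)benzene | CC(OC)(OC)CCCCCCCCCCc1ccccc1
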